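- The constants of the steps were hidden, so I read one from the runs: a tail constant for the isomer after its peak, an apparent first-order constant.

| flask | substrate | remark | time |
|---|---|---|---|
| midnight | 0.42 M | run made earlier |  |
| summer | 0.66 M | run made earlier |  |
| flask | 0.30 M |  | 12 min |

| run | time / min | target / % | isomer of the product / % | substrate / % |
|---|---|---|---|---|
| midnight | 1.00 | 12.2 | 56.3 | 31.8 |
| midnight | 2.00 | 22.1 | 63.3 | 14.3 |
| midnight | 3.00 | 31.8 | 58.8 | 7.4 |
| midnight | 4.00 | 36.8 | 51.1 | 8.3 |
| midnight | 5.00 | 44.1 | 46.7 | 5.6 |
| midnight | 6.00 | 50.8 | 41.9 | 6.0 |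
| midnight | 8.00 | 57.6 | 35.2 | 3.8 |
| summer | 0.500 | 7.3 | 35.7 | 53.2 |
| summer | 0.833 | 9.6 | 49.1 | 35.8 |
| summer | 1.33 | 18.1 | 57.5 | 21.5 |
| summer | 2.00 | 23.1 | 61.1 | 14.9 |
| summer | 3.00 | 31.6 | 56.2 | 9.5 |
| summer | 5.00 | 46.1 | 45.1 | 6.6 |
| summer | 8.00 | 60.9 | 31.0 | 4.1 |

(each reading ± 1 percentage point)

- in percentages every species weighs as the substrate in it: one homo dimer counts as two
- for target the crystals are counted in
- as a solid, counted per litre of solution: crystals
- steps thought possible: substrate <-> target; 2 substrate -> homo dimer; target <-> isomer of the product; crystals <-> target; isomer of the product <-> substrate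

* share of target in target plus isomer of the product at 2.0 s
* share of target in target plus isomer of the product at 40 s
* share of target in target plus isomer of the product at 12 min
* which of target and isomer of the product there is more of at 12 min

- At 3.00 min the midnight run held less substrate, 7.4 % of the charge, than isomer, 58.8 %, so I read the later fall of isomer as its net loss.
- In the midnight run isomer read 35.2 % at 8.00 min, which gave 0.103 min⁻¹.
- Running that on from the midnight reading to 12 min put isomer at an estimated 23.3 % of the charge. Target plus isomer stood at 92.8 % in the last midnight reading, and with that sum held the estimated share came to 74.8 %.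
- The weak link was the charge, since the flask is more dilute than either run. Summer's last stretch gave 0.119 min⁻¹, faster than the midnight reading, though that is a thin reading against the scatter.
- Carrying the line through both runs down to 0.30 M gave 0.0944 min⁻¹: this is the tail constant, the fraction of the isomer lost per minute after its peak.
- From the same midnight reading, that estimate put isomer in the flask at 25.1 %, and I committed to a share of 72.9 %, with target ahead.
- The forecast gave 13.5 % at 2.0 s, 16.5 % at 40 s and 74 % at 12 min, with target ahead, 1.1 percentage points above my share: “Summer ran slightly ahead of midnight, so I shade the share down a little.”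
- The flask gave 12.8 %, 16.0 % and 70.9 %, with target ahead.

    substrate ⇌ target (K = 2.40, k = 0.00270 s⁻¹)
    2 substrate → homo dimer (k = 0.00110 M⁻¹ s⁻¹)
    target ⇌ isomer of the product (K = 3.00, k = 0.00940 s⁻¹)
    crystals ⇌ target, rate k4*(cs4 - [target]) while solid is left; crystals form when [target] > cs4 (solubility = 15.0 mM, k = 0.0390 s⁻¹)
    isomer of the product ⇌ substrate (k = 0.00260 s⁻¹)

- At 12.0 min the flask made isomer at 0.0139 of the rate at which it was used, each step taken net, and it held 27.4 % of the charge against my 25.1 %. In the flask dissolved target was made at 0.938 of its rate of use, while crystals reached 61.0 %. The tail constant, run from the same midnight reading for the neighbour charged with 0.075 M, gave 25.1 % again, but at 12.0 min that neighbour held more isomer, 62.6 %, with crystals at 8.04 %.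

Readings and results were computed for an exercise; the scatter is artificial.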